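**Plan**
- Retrosynthesis: the C4–O–C4 ether is cut at C4 of the (2S,3R,4R) flavan (flavan-4-yl cation plus the 4-OH of the (2R,3R,4R) flavan). Then C4–C4a of each pyran ring is cut (arene plus aldehyde), then each O1–C2 aryl ether (phenoxide plus aryl glycidate).
- Forward: 2,3-bis(benzyloxy)phenol opens a trans- and a cis-glycidate. The pyran ring of the 2,3-trans unit is closed first and that of the all-cis (2R,3R,4R) unit last; the ether is then made and all benzyl groups are removed.
- Enabling feature: in the (2R,3R,4R) ring, C4a is ortho to O1 and para to O7 (a nucleophilic arene carbon), and O3 and O4 are cis. One tin atom can therefore hold the C3 ether oxygen and the C4 carbonyl oxygen (chelate O3–C3–C4–O4) while C4a bonds to C4.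
- Stereochemistry: C2/C3 of each unit come from catalytic asymmetric epoxidation (Shi for trans, Jacobsen–Katsuki for cis) followed by SN2 inversion at the benzylic carbon. C4 of the all-cis unit comes from the chelate (2-aryl equatorial, O3 axial, O4 equatorial). C4 of the other unit comes from pseudo-axial capture of its cation trans to the 2-aryl group.

Key step: step 15

Remark: compounds 11 and 12 are drawn as the expected 3,4-cis epimer at C4; this centre is ionised in step 16, so either epimer serves.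

**Route**

Step 1
Reactants: 1 2,3-dihydroxybenzaldehyde
Product: 2 2,3-bis(benzyloxy)benzaldehyde
Conditions: BnBr (2.3 equiv), K2CO3, DMF, 60 °C
Reagents that add atoms: benzyl bromide, BrCc1ccccc1
Why: Williamson ether synthesis in which carbonate in DMF alkylates both phenols, the hydrogen-bonded 2-OH included, with no stereocentre involved.

Step 2
Reactants: 2 2,3-bis(benzyloxy)benzaldehyde
Product: 4 2,3-bis(benzyloxy)phenol, via aryl formate 3 (not isolated)
Conditions: mCPBA, CH2Cl2, rt; then K2CO3 (cat.), MeOH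
Reagents that add atoms: 3-chloroperbenzoic acid, OOC(=O)c1cccc(Cl)c1
Why: Baeyer–Villiger (Dakin-type) oxidation in which the electron-rich aryl group migrates to give the formate, which mild methanolysis converts to the phenol.

Step 3
Reactants: 5 4-(benzyloxy)benzaldehyde
Product: 6 methyl (2E)-3-[4-(benzyloxy)phenyl]prop-2-enoate
Conditions: (MeO)2P(O)CH2CO2Me, NaH, THF, 0 °C to rt
Reagents that add atoms: trimethyl phosphonoacetate, COC(=O)CP(=O)(OC)OC
Why: Horner–Wadsworth–Emmons olefination with a stabilised phosphonate, which should give the E-cinnamate.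

Step 4
Reactants: 6 methyl (2E)-3-[4-(benzyloxy)phenyl]prop-2-enoate
Product: 7 methyl (2S,3R)-3-[4-(benzyloxy)phenyl]oxirane-2-carboxylate (trans-glycidate)
Conditions: D-fructose-derived Shi ketone (diacetate type, 0.3 equiv), Oxone, NaHCO3, Bu4NHSO4 (cat.), MeCN/aq. Na2EDTA, 0 °C
Reagents that add atoms: Oxone (active component potassium peroxymonosulfate), OOS(=O)(=O)[O-].[K+]
Why: Shi asymmetric epoxidation, in which the chiral dioxirane transfers oxygen through a spiro transition state to one face of the trans-alkene and should set C2 (S) and C3 (R) together (the enantiomeric ketone would be used if the opposite sense were found).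

Step 5
Reactants: 7 methyl (2S,3R)-3-[4-(benzyloxy)phenyl]oxirane-2-carboxylate; 4 2,3-bis(benzyloxy)phenol
Product: 8 methyl (2S,3S)-3-[2,3-bis(benzyloxy)phenoxy]-3-[4-(benzyloxy)phenyl]-2-hydroxypropanoate (anti)
Conditions: Cs2CO3 (0.2 equiv), DMF, 50 °C
Reagents that add atoms: none
Why: Base-catalysed SN2 opening of the epoxide by the phenoxide at the benzylic C3 with inversion, which converts the trans-epoxide into the anti (2S,3S) aryl ether and leaves C2 untouched.

Step 6
Reactants: 8 methyl (2S,3S)-3-[2,3-bis(benzyloxy)phenoxy]-3-[4-(benzyloxy)phenyl]-2-hydroxypropanoate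
Product: 9 methyl (2S,3S)-2-(benzyloxy)-3-[2,3-bis(benzyloxy)phenoxy]-3-[4-(benzyloxy)phenyl]propanoate
Conditions: BnBr, Ag2O, CH2Cl2, rt, dark
Reagents that add atoms: benzyl bromide, BrCc1ccccc1
Why: Silver(I) oxide-mediated Williamson benzylation, chosen because it is not basic enough to trigger β-elimination of the aryloxide or epimerisation at C2.

Step 7
Reactants: 9 methyl (2S,3S)-2-(benzyloxy)-3-[2,3-bis(benzyloxy)phenoxy]-3-[4-(benzyloxy)phenyl]propanoate
Product: 10 (2S,3S)-2-(benzyloxy)-3-[2,3-bis(benzyloxy)phenoxy]-3-[4-(benzyloxy)phenyl]propanal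
Conditions: DIBAL-H (1.1 equiv), CH2Cl2, −78 °C; Rochelle salt work-up
Reagents that add atoms: none
Why: DIBAL-H half-reduction of an α-alkoxy ester, in which the chelated aluminium hemiacetal survives at −78 °C and releases the aldehyde only on work-up without touching the two stereocentres.

Step 8
Reactants: 10 (2S,3S)-2-(benzyloxy)-3-[2,3-bis(benzyloxy)phenoxy]-3-[4-(benzyloxy)phenyl]propanal
Product: 11 (2S,3R,4R)-3,7,8-tris(benzyloxy)-2-[4-(benzyloxy)phenyl]-3,4-dihydro-2H-chromen-4-ol (2,3-trans-3,4-cis)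
Conditions: SnCl4 (1.1 equiv), CH2Cl2, −78 °C; H2O quench
Reagents that add atoms: none
Why: Intramolecular Friedel–Crafts hydroxyalkylation in which the arene carbon ortho to the ether oxygen and para to a benzyloxy group adds to the tin-activated aldehyde (6-exo-trig) and closes the first pyran ring with C2 and C3 carried over, the 4-OH being expected pseudo-axial (3,4-cis).

Step 9
Reactants: 11 (2S,3R,4R)-3,7,8-tris(benzyloxy)-2-[4-(benzyloxy)phenyl]-3,4-dihydro-2H-chromen-4-ol
Product: 12 (2S,3S,4R)-3,7,8-tris(benzyloxy)-2-[4-(benzyloxy)phenyl]-3,4-dihydro-2H-chromen-4-yl 2,2,2-trichloroethanimidate (same spatial arrangement as 11; the C3 descriptor changes by CIP rank only)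
Conditions: Cl3CCN, DBU (0.1 equiv), CH2Cl2, 0 °C; used crude
Reagents that add atoms: trichloroacetonitrile, N#CC(Cl)(Cl)Cl
Why: Base-catalysed addition of the alcohol to trichloroacetonitrile (trichloroacetimidate formation) turns the 4-OH into a leaving group that mild acid can ionise, with retention at C4 because only the O–H bond reacts.

Step 10
Reactants: 5 4-(benzyloxy)benzaldehyde
Product: 13 methyl (2Z)-3-[4-(benzyloxy)phenyl]prop-2-enoate
Conditions: (CF3CH2O)2P(O)CH2CO2Me, KHMDS, 18-crown-6, THF, −78 °C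
Reagents that add atoms: methyl bis(2,2,2-trifluoroethyl)phosphonoacetate, COC(=O)CP(=O)(OCC(F)(F)F)OCC(F)(F)F
Why: Still–Gennari olefination, in which the trifluoroethyl phosphonate under dissociating conditions eliminates from the kinetic adduct and should give the Z-cinnamate.

Step 11
Reactants: 13 methyl (2Z)-3-[4-(benzyloxy)phenyl]prop-2-enoate
Product: 14 methyl (2S,3S)-3-[4-(benzyloxy)phenyl]oxirane-2-carboxylate (cis-glycidate)
Conditions: (S,S)-Jacobsen Mn(salen)Cl (5 mol%), 4-phenylpyridine N-oxide, aq. NaOCl (pH 11.3), CH2Cl2, 0 °C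
Reagents that add atoms: sodium hypochlorite, [Na+].[O-]Cl
Why: Jacobsen–Katsuki epoxidation of a cis-disubstituted conjugated alkene, in which the (S,S)-Mn(salen) oxo species delivers oxygen to one face by side-on approach and should give the cis-epoxide with C2 (S) and C3 (S).

Step 12
Reactants: 14 methyl (2S,3S)-3-[4-(benzyloxy)phenyl]oxirane-2-carboxylate; 4 2,3-bis(benzyloxy)phenol
Product: 15 methyl (2S,3R)-3-[2,3-bis(benzyloxy)phenoxy]-3-[4-(benzyloxy)phenyl]-2-hydroxypropanoate (syn)
Conditions: Cs2CO3 (0.2 equiv), DMF, 50 °C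
Reagents that add atoms: none
Why: The same SN2 epoxide opening as in step 5, in which inversion at the benzylic C3 of the cis-epoxide gives the syn (2S,3R) aryl ether, the relative configuration that becomes 2,3-cis in the ring.

Step 13
Reactants: 15 methyl (2S,3R)-3-[2,3-bis(benzyloxy)phenoxy]-3-[4-(benzyloxy)phenyl]-2-hydroxypropanoate
Product: 16 methyl (2S,3R)-2-(benzyloxy)-3-[2,3-bis(benzyloxy)phenoxy]-3-[4-(benzyloxy)phenyl]propanoate
Conditions: BnBr, Ag2O, CH2Cl2, rt, dark
Reagents that add atoms: benzyl bromide, BrCc1ccccc1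
Why: Silver(I) oxide-mediated Williamson benzylation installs the ether oxygen that will chelate in step 15 without base-induced elimination or epimerisation.

Step 14
Reactants: 16 methyl (2S,3R)-2-(benzyloxy)-3-[2,3-bis(benzyloxy)phenoxy]-3-[4-(benzyloxy)phenyl]propanoate
Product: 17 (2S,3R)-2-(benzyloxy)-3-[2,3-bis(benzyloxy)phenoxy]-3-[4-(benzyloxy)phenyl]propanal
Conditions: DIBAL-H (1.1 equiv), CH2Cl2, −78 °C; Rochelle salt work-up; used at once
Reagents that add atoms: none
Why: DIBAL-H half-reduction of the α-benzyloxy ester through the aluminium hemiacetal that is stable at −78 °C, which should leave both stereocentres intact.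

Step 15
Reactants: 17 (2S,3R)-2-(benzyloxy)-3-[2,3-bis(benzyloxy)phenoxy]-3-[4-(benzyloxy)phenyl]propanal
Product: 18 (2R,3R,4R)-3,7,8-tris(benzyloxy)-2-[4-(benzyloxy)phenyl]-3,4-dihydro-2H-chromen-4-ol (all-cis)
Conditions: SnCl4 (1.1 equiv), CH2Cl2, −78 °C; H2O quench
Reagents that add atoms: none
Why: SnCl4 binds the aldehyde oxygen and the C3 benzyloxy oxygen of 17 in a five-membered chelate, and the arene carbon that becomes C4a (ortho to O1, para to the C7 benzyloxy group) adds to the activated carbonyl carbon, after which proton loss restores the aromatic ring (intramolecular Friedel–Crafts hydroxyalkylation). The closest known reaction types are chelation-controlled additions of π-nucleophiles to α-benzyloxy aldehydes and Lewis-acid cyclisations of 3-aryloxypropanals to chroman-4-ols. The pyran ring closes in the 6-exo-trig mode by forming C4–C4a, the C=O bond staying outside the ring. C2 and C3 are carried over unchanged from 17, and the new centre C4 is controlled by the chelate: with the 2-aryl group equatorial the C3–O bond is axial, and the carbonyl oxygen can stay on the same tin atom only if it ends equatorial, that is cis to O3 and to the aryl group (4R). The step needs regioselectivity, secured because the only free position ortho to O1 is also the one para to O7; chemoselectivity, secured because the 4-benzyloxyphenyl ring and the benzyl groups are far weaker nucleophiles; and diastereoselectivity, secured by the chelating benzyl ether at O3 and by the low temperature, which should also keep the benzylic C2–O1 bond and the product alkoxide from ionising.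

Step 16
Reactants: 18 (2R,3R,4R)-3,7,8-tris(benzyloxy)-2-[4-(benzyloxy)phenyl]-3,4-dihydro-2H-chromen-4-ol; 12 (2S,3S,4R)-3,7,8-tris(benzyloxy)-2-[4-(benzyloxy)phenyl]-3,4-dihydro-2H-chromen-4-yl 2,2,2-trichloroethanimidate
Product: 19 octa-O-benzyl ether of the target, (2R,3R,4R)-3,7,8-tris(benzyloxy)-2-[4-(benzyloxy)phenyl]-4-{[(2S,3R,4R)-3,7,8-tris(benzyloxy)-2-[4-(benzyloxy)phenyl]-3,4-dihydro-2H-chromen-4-yl]oxy}-3,4-dihydro-2H-chromene
Conditions: 12 (1.5 equiv), TMSOTf (0.1 equiv), 4 Å MS, CH2Cl2, −78 °C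
Reagents that add atoms: none
Why: Acid-catalysed trichloroacetimidate etherification (Schmidt-type, as in PMB-imidate protection), in which 12 ionises to the flavan-4-yl cation stabilised by the para oxygen at C7 and the 4-OH of 18 should add pseudo-axially on the face trans to the 2-aryl group of the cation, giving the 3,4-cis (4R) linkage while C4 of 18 keeps its configuration because only its O–H bond reacts.

Step 17
Reactants: 19 octa-O-benzyl ether of the target
Product: 20 the target, (2R,3R,4R)-2-(4-hydroxyphenyl)-4-{[(2S,3R,4R)-3,7,8-trihydroxy-2-(4-hydroxyphenyl)-3,4-dihydro-2H-chromen-4-yl]oxy}-3,4-dihydro-2H-chromene-3,7,8-triol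
Conditions: H2 (1 atm), Pd(OH)2/C, THF/MeOH, rt, monitored closely
Reagents that add atoms: none
Why: Catalytic hydrogenolysis over Pearlman's catalyst cleaves the eight benzyl ethers, the aryl benzyl ethers fastest, and is stopped as soon as the two aliphatic ones are gone so that the more hindered secondary benzylic C–O bonds of the flavan skeleton should survive.

**Compound list**

1 | 2,3-dihydroxybenzaldehyde | O=Cc1cccc(O)c1O | starting material
2 | 2,3-bis(benzyloxy)benzaldehyde | O=Cc1cccc(OCc2ccccc2)c1OCc1ccccc1 | intermediate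
3 | 2,3-bis(benzyloxy)phenyl formate | O=COc1cccc(OCc2ccccc2)c1OCc1ccccc1 | intermediate
4 | 2,3-bis(benzyloxy)phenol | Oc1cccc(OCc2ccccc2)c1OCc1ccccc1 | intermediate
5 | 4-(benzyloxy)benzaldehyde | O=Cc1ccc(OCc2ccccc2)cc1 | starting material
6 | methyl (2E)-3-[4-(benzyloxy)phenyl]prop-2-enoate | COC(=O)/C=C/c1ccc(OCc2ccccc2)cc1 | intermediate
7 | methyl (2S,3R)-3-[4-(benzyloxy)phenyl]oxirane-2-carboxylate | COC(=O)[C@H]1O[C@@H]1c1ccc(OCc2ccccc2)cc1 | intermediate
8 | methyl (2S,3S)-3-[2,3-bis(benzyloxy)phenoxy]-3-[4-(benzyloxy)phenyl]-2-hydroxypropanoate | COC(=O)[C@@H](O)[C@@H](Oc1cccc(OCc2ccccc2)c1OCc1ccccc1)c1ccc(OCc2ccccc2)cc1 | intermediate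
9 | methyl (2S,3S)-2-(benzyloxy)-3-[2,3-bis(benzyloxy)phenoxy]-3-[4-(benzyloxy)phenyl]propanoate | COC(=O)[C@@H](OCc1ccccc1)[C@@H](Oc1cccc(OCc2ccccc2)c1OCc1ccccc1)c1ccc(OCc2ccccc2)cc1 | intermediate
10 | (2S,3S)-2-(benzyloxy)-3-[2,3-bis(benzyloxy)phenoxy]-3-[4-(benzyloxy)phenyl]propanal | O=C[C@@H](OCc1ccccc1)[C@@H](Oc1cccc(OCc2ccccc2)c1OCc1ccccc1)c1ccc(OCc2ccccc2)cc1 | intermediate
11 | (2S,3R,4R)-3,7,8-tris(benzyloxy)-2-[4-(benzyloxy)phenyl]-3,4-dihydro-2H-chromen-4-ol | O[C@@H]1c2ccc(OCc3ccccc3)c(OCc3ccccc3)c2O[C@@H](c2ccc(OCc3ccccc3)cc2)[C@@H]1OCc1ccccc1 | intermediate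
12 | (2S,3S,4R)-3,7,8-tris(benzyloxy)-2-[4-(benzyloxy)phenyl]-3,4-dihydro-2H-chromen-4-yl 2,2,2-trichloroethanimidate | N=C(O[C@@H]1c2ccc(OCc3ccccc3)c(OCc3ccccc3)c2O[C@@H](c2ccc(OCc3ccccc3)cc2)[C@@H]1OCc1ccccc1)C(Cl)(Cl)Cl | intermediate
13 | methyl (2Z)-3-[4-(benzyloxy)phenyl]prop-2-enoate | COC(=O)/C=C\c1ccc(OCc2ccccc2)cc1 | intermediate
14 | methyl (2S,3S)-3-[4-(benzyloxy)phenyl]oxirane-2-carboxylate | COC(=O)[C@H]1O[C@H]1c1ccc(OCc2ccccc2)cc1 | intermediate
15 | methyl (2S,3R)-3-[2,3-bis(benzyloxy)phenoxy]-3-[4-(benzyloxy)phenyl]-2-hydroxypropanoate | COC(=O)[C@@H](O)[C@H](Oc1cccc(OCc2ccccc2)c1OCc1ccccc1)c1ccc(OCc2ccccc2)cc1 | intermediate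
16 | methyl (2S,3R)-2-(benzyloxy)-3-[2,3-bis(benzyloxy)phenoxy]-3-[4-(benzyloxy)phenyl]propanoate | COC(=O)[C@@H](OCc1ccccc1)[C@H](Oc1cccc(OCc2ccccc2)c1OCc1ccccc1)c1ccc(OCc2ccccc2)cc1 | intermediate
17 | (2S,3R)-2-(benzyloxy)-3-[2,3-bis(benzyloxy)phenoxy]-3-[4-(benzyloxy)phenyl]propanal | O=C[C@@H](OCc1ccccc1)[C@H](Oc1cccc(OCc2ccccc2)c1OCc1ccccc1)c1ccc(OCc2ccccc2)cc1 | intermediate
18 | (2R,3R,4R)-3,7,8-tris(benzyloxy)-2-[4-(benzyloxy)phenyl]-3,4-dihydro-2H-chromen-4-ol | c1ccccc1COc1ccc([C@H]2Oc3c(ccc(OCc4ccccc4)c3OCc3ccccc3)[C@@H](O)[C@H]2OCc2ccccc2)cc1 | intermediate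
19 | octa-O-benzyl ether of the target | c1ccccc1COc1ccc([C@H]2Oc3c(ccc(OCc4ccccc4)c3OCc3ccccc3)[C@@H](O[C@@H]3c4ccc(OCc5ccccc5)c(OCc5ccccc5)c4O[C@@H](c4ccc(OCc5ccccc5)cc4)[C@@H]3OCc3ccccc3)[C@H]2OCc2ccccc2)cc1 | intermediate
20 | (2R,3R,4R)-2-(4-hydroxyphenyl)-4-{[(2S,3R,4R)-3,7,8-trihydroxy-2-(4-hydroxyphenyl)-3,4-dihydro-2H-chromen-4-yl]oxy}-3,4-dihydro-2H-chromene-3,7,8-triol | Oc1ccc([C@H]2Oc3c(ccc(O)c3O)[C@@H](O[C@@H]3c4ccc(O)c(O)c4O[C@@H](c4ccc(O)cc4)[C@@H]3O)[C@H]2O)cc1 | target

**Totals and risks**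

Total step count: 17. Longest linear sequence: 9 steps (1, 2, 5, 6, 7, 8, 9, 16, 17).

Step 16 (most at risk). What may go wrong:
- poor facial selectivity in the capture of the flavan-4-yl cation (attack cis to its 2-aryl group would give the 3,4-trans ether);
- acid-triggered ionisation of the acceptor at its own C4–O bond;
- rearrangement of the imidate to the N-linked amide;
- C-alkylation at C6 of the acceptor.

Step 15. What may go wrong:
- loss of chelation control (attack through the open, dipole-opposed arrangement would give the 3,4-trans alcohol);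
- ionisation of the benzylic C2–O1 ether or of the product alcohol by the Lewis acid;
- β-elimination of the aryloxide from the aldehyde.

Fallback: the route is left at 16. The ester is cleaved with Me3SnOH to (2S,3R)-2-(benzyloxy)-3-[2,3-bis(benzyloxy)phenoxy]-3-[4-(benzyloxy)phenyl]propanoic acid F1. Trifluoroacetic anhydride in CH2Cl2 at 0 °C converts it into the mixed anhydride (2S,3R)-2-(benzyloxy)-3-[2,3-bis(benzyloxy)phenoxy]-3-[4-(benzyloxy)phenyl]propanoic trifluoroacetic anhydride F2. This should close the ring by intramolecular Friedel–Crafts acylation to (2R,3S)-3,7,8-tris(benzyloxy)-2-[4-(benzyloxy)phenyl]-2,3-dihydro-4H-chromen-4-one F3. Reduction with NaBH4 at −20 °C then delivers hydride axially, anti to the axial 3-benzyloxy group, so that the 4-OH ends equatorial and all-cis. The fallback returns to the route at 18.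

Step 17. What may go wrong:
- over-reduction, that is hydrogenolysis of the two benzylic C4–O bonds of the interflavanyl ether (or of C2–O1) before the two aliphatic benzyl ethers are cleaved;
- incomplete debenzylation if the reaction is stopped early.

Fallback: the order of events is changed and the route is left at 18 and 11. Each monomer, which carries a benzylic alcohol and not a benzylic ether at C4, is debenzylated separately by hydrogenolysis. This gives (2R,3R,4R)-2-(4-hydroxyphenyl)-3,4-dihydro-2H-chromene-3,4,7,8-tetrol F4 and (2S,3R,4R)-2-(4-hydroxyphenyl)-3,4-dihydro-2H-chromene-3,4,7,8-tetrol F5. The two free flavan-3,4-diols are then united under dilute acid (0.05 M HCl, aqueous dioxane, rt), the acid-catalysed condensation known for free flavan-3,4-diols. F5, with its pseudo-axial 4-OH, should ionise preferentially and be captured by the pseudo-equatorial 4-OH of F4. The fallback returns to the route at 20.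

Further compounds
F1 | step 15 | (2S,3R)-2-(benzyloxy)-3-[2,3-bis(benzyloxy)phenoxy]-3-[4-(benzyloxy)phenyl]propanoic acid | OC(=O)[C@@H](OCc1ccccc1)[C@H](Oc1cccc(OCc2ccccc2)c1OCc1ccccc1)c1ccc(OCc2ccccc2)cc1
F2 | step 15 | (2S,3R)-2-(benzyloxy)-3-[2,3-bis(benzyloxy)phenoxy]-3-[4-(benzyloxy)phenyl]propanoic trifluoroacetic anhydride | FC(F)(F)C(=O)OC(=O)[C@@H](OCc1ccccc1)[C@H](Oc1cccc(OCc2ccccc2)c1OCc1ccccc1)c1ccc(OCc2ccccc2)cc1
F3 | step 15 | (2R,3S)-3,7,8-tris(benzyloxy)-2-[4-(benzyloxy)phenyl]-2,3-dihydro-4H-chromen-4-one | c1ccccc1COc1ccc([C@H]2Oc3c(ccc(OCc4ccccc4)c3OCc3ccccc3)C(=O)[C@H]2OCc2ccccc2)cc1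
F4 | step 17 | (2R,3R,4R)-2-(4-hydroxyphenyl)-3,4-dihydro-2H-chromene-3,4,7,8-tetrol | Oc1ccc([C@H]2Oc3c(ccc(O)c3O)[C@@H](O)[C@H]2O)cc1
F5 | step 17 | (2S,3R,4R)-2-(4-hydroxyphenyl)-3,4-dihydro-2H-chromene-3,4,7,8-tetrol | O[C@@H]1c2ccc(O)c(O)c2O[C@@H](c2ccc(O)cc2)[C@@H]1O
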